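In Monday's run the target trails far behind the starting material: at 80.0 min the reading of target is 0.4%, far less than the 67.4% of the charged starting material consumed by then.

- Monday's: starting material 0.10 M; second substrate 0.20 M; enzyme 2.5 µM; run made earlier
- flask: starting material 0.10 M; second substrate 0.100 M; enzyme 2.5 µM; time 10 h

- Monday's (time / min: target / %, starting material / %): 25.0: 0, 61.6; 50.0: 0, 44.2; 80.0: 0.4, 32.6; 90.0: 1.1, 29.8; 120: 3.6, 22.6

(readings scatter by 0.3 percentage points)

- the earlier runs were read with a standard deviation of 0.3 percentage points
- a reading or a percentage of target counts all its forms, free or not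

* the best time, 10 h at the latest, for target
* the amount of target, in percent of the starting material charged, at that time

I work with the fraction left, f. In Monday's run (1/f − 1)/t holds steady, 0.0249 min⁻¹ at 25.0 min and κ = 0.0252 min⁻¹ at 50.0 min, which marks a second-order loss with first half-life 1/κ. Monday's target readings, extrapolated back, start at 76.8 min, the induction period. I take this as the time the enzyme needs to consume the second substrate, so it scales with c(second substrate)/c(enzyme), giving 38.4 min in this flask.

N = κ · t(lag) = 0.970

f = 1/(1 + N) = 50.8%

N is the lag counted in first half-lives of the starting material, and f is the stock this flask should hold when target begins. One number is not enough for the height, though: at 120 min Monday's reading of starting material lies 2.2 percentage points under this curve, with 3.6% of target read at the same time.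

The forecast gives 10% at 10 h, in its words “No loss of target is seen, so the best time is probably the limit”.

This flask peaks at 10.0% at 5.11 h.

    starting material + enzyme ⇌ complex A (K = 2.21 L mol⁻¹, k = 19000 L mol⁻¹ s⁻¹)
    complex A ⇌ enzyme + target (K = 0.480 M, k = 10.1 s⁻¹)
    second substrate + enzyme ⇌ complex B (K = 828 L mol⁻¹, k = 57800 L mol⁻¹ s⁻¹)
    complex B → enzyme + second product (k = 17.0 s⁻¹)
    crystals ⇌ target, rate k5*(cs5 - [target]) while solid is left; crystals form when [target] > cs5 (solubility = 0.0770 M, k = 0.00253 s⁻¹)
    2 starting material → homo dimer (k = 0.00208 L mol⁻¹ s⁻¹)

In this flask half of the turnover of complex B into enzyme and second product up to 10.0 h is done by 0.335 h, close to half my lag, 0.320 h. With 1.0 × 10⁻⁵ M of enzyme and the other charges held, N falls to 0.242, so 80.5% of the starting material should be left when target begins, and that flask reaches 22.6% of target.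

All runs come from a simulation for an exercise; scatter was added.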